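**Retrosynthetic overview**

1. Ring 1 (O1, C2, C3, C3a–C7a; its benzo part is ring A, styryl at C6) and ring 2 (primed atoms; its benzo part is ring B, bonded through C6' to C3; C3' carries the resorcinyl ring) are both cut at the O–CH bonds O1–C2 and O1'–C2'. They are closed together in the last step from an open bis(4-oxybenzylic alcohol) whose nine phenols are MOM ethers and which already carries the (E)-styryl group.
2. Feature: C2 and C2' each bear a 4-oxygenated phenyl group, so each ionises to a p-quinone-methide-type cation. Each sits next to C3 (C3'), whose aryl carbon C3a (C3a') is flanked by two oxygens that are equivalent by rotation, so either oxygen closes the same five-membered ring and the closure can equilibrate to trans.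
3. The open bis(carbinol) comes from a bis(1,2,2-triarylethanone) by asymmetric transfer hydrogenation with dynamic kinetic resolution, which fixes C3 and C3' while they are still enolisable.
4. The bis(ketone) comes from four palladium-catalysed α-arylations on two molecules of MOM-protected 4'-hydroxyacetophenone: C3'–resorcinyl ring, C3'–C3a' (iodide of ring B), C6'–CH2 (chloride of ring B) and C3–C3a (bromide of ring A, stilbene installed beforehand by Horner–Wadsworth–Emmons olefination).
5. Ring order: no heterocycle before the end; rings 1 and 2 form in the same final operation, which also removes every protecting group.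

Key step: step 15

Remark: the (S,S)-catalyst of step 14 is chosen on the assumption that the 2,6-dioxygenated aryl group is the large substituent in the Felkin–Anh sense (were it the other α-aryl group, the (R,R)-catalyst would be taken); 5-chlororesorcinol and diethyl (4-hydroxybenzyl)phosphonate are taken as purchasable.

**Route**

Step 1
Reactants: 1 4'-hydroxyacetophenone
Product: 2 1-[4-(methoxymethoxy)phenyl]ethan-1-one
Conditions: MOMCl, i-Pr2NEt, CH2Cl2, 0 °C to rt
Reagents that add atoms: chloromethyl methyl ether (MOMCl), COCCl
Why: O-alkylation of the phenol with the α-chloro ether gives an acetal ether that tolerates alkoxide base and zerovalent palladium and is shed in the final acid step.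

Step 2
Reactants: 3 5-bromoresorcinol
Product: 4 1-bromo-3,5-bis(methoxymethoxy)benzene
Conditions: MOMCl (2.5 equiv), i-Pr2NEt, CH2Cl2, 0 °C to rt
Reagents that add atoms: chloromethyl methyl ether (MOMCl), COCCl
Why: double O-alkylation of the resorcinol under the conditions of step 1 leaves the aryl bromide untouched.

Step 3
Reactants: 2 1-[4-(methoxymethoxy)phenyl]ethan-1-one; 4 1-bromo-3,5-bis(methoxymethoxy)benzene
Product: 5 2-[3,5-bis(methoxymethoxy)phenyl]-1-[4-(methoxymethoxy)phenyl]ethan-1-one
Conditions: Pd2(dba)3 (cat.), rac-BINAP, NaOtBu, THF, 70 °C; 2 in slight excess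
Reagents that add atoms: none
Why: palladium-catalysed α-arylation of a methyl ketone enolate (Buchwald–Hartwig type) with an unhindered aryl bromide, held at the mono-arylated deoxybenzoin by the chelating bisphosphine and the excess of ketone.

Step 4
Reactants: 6 5-chlororesorcinol
Product: 7 1-chloro-3,5-bis(methoxymethoxy)benzene
Conditions: MOMCl (2.5 equiv), i-Pr2NEt, CH2Cl2, 0 °C to rt
Reagents that add atoms: chloromethyl methyl ether (MOMCl), COCCl
Why: double O-alkylation as in step 2 gives the two directing groups needed for the metalation of step 5.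

Step 5
Reactants: 7 1-chloro-3,5-bis(methoxymethoxy)benzene
Product: 9 5-chloro-2-iodo-1,3-bis(methoxymethoxy)benzene, via aryllithium 8 (not isolated)
Conditions: n-BuLi, THF, −78 to −40 °C; then I2, −78 °C to rt
Reagents that add atoms: iodine, II
Why: directed ortho-metalation takes the proton flanked by both coordinating OMOM groups (chlorine does not exchange with n-BuLi at this temperature and lies para to the lithiated carbon, so no aryne can form), and the aryllithium is iodinated.

Step 6
Reactants: 5 2-[3,5-bis(methoxymethoxy)phenyl]-1-[4-(methoxymethoxy)phenyl]ethan-1-one; 9 5-chloro-2-iodo-1,3-bis(methoxymethoxy)benzene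
Product: 10 rac-2-[4-chloro-2,6-bis(methoxymethoxy)phenyl]-2-[3,5-bis(methoxymethoxy)phenyl]-1-[4-(methoxymethoxy)phenyl]ethan-1-one
Conditions: Pd2(dba)3 (cat.), Xantphos, NaOtBu, toluene, 90 °C; 9 in slight excess
Reagents that add atoms: none
Why: α-arylation of a deoxybenzoin enolate to a 1,2,2-triarylethanone, in which zerovalent palladium with this bisphosphine inserts into C–I and not into C–Cl and the product is too hindered to be arylated again; C3' arises racemic and stays enolisable, as the later dynamic reduction requires.

Step 7
Reactants: 10 rac-2-[4-chloro-2,6-bis(methoxymethoxy)phenyl]-2-[3,5-bis(methoxymethoxy)phenyl]-1-[4-(methoxymethoxy)phenyl]ethan-1-one; 2 1-[4-(methoxymethoxy)phenyl]ethan-1-one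
Product: 11 rac-2-[3,5-bis(methoxymethoxy)phenyl]-2-{2,6-bis(methoxymethoxy)-4-[2-(4-(methoxymethoxy)phenyl)-2-oxoethyl]phenyl}-1-[4-(methoxymethoxy)phenyl]ethan-1-one
Conditions: Pd(OAc)2 (cat.), XPhos, NaOtBu (3.5 equiv), toluene, 100 °C; 2 (3 equiv)
Reagents that add atoms: none
Why: α-arylation of the methyl ketone with the unhindered aryl chloride under a bulky dialkylbiarylphosphine, while the triarylethanone C–H is masked as a hindered enolate that does not couple and the excess of 2 suppresses double arylation.

Step 8
Reactants: 12 methyl 4-bromo-3,5-dihydroxybenzoate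
Product: 13 methyl 4-bromo-3,5-bis(methoxymethoxy)benzoate
Conditions: MOMCl (2.5 equiv), i-Pr2NEt, CH2Cl2, 0 °C to rt
Reagents that add atoms: chloromethyl methyl ether (MOMCl), COCCl
Why: the two phenols flanking the bromide are alkylated under the same mild amine-base conditions, which the ester tolerates.

Step 9
Reactants: 13 methyl 4-bromo-3,5-bis(methoxymethoxy)benzoate
Product: 14 [4-bromo-3,5-bis(methoxymethoxy)phenyl]methanol
Conditions: i-Bu2AlH (2.5 equiv), CH2Cl2, −78 to 0 °C
Reagents that add atoms: none
Why: hydride reduction of the ester to the primary alcohol, with aryl bromide and acetal ethers inert to the aluminium hydride.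

Step 10
Reactants: 14 [4-bromo-3,5-bis(methoxymethoxy)phenyl]methanol
Product: 15 4-bromo-3,5-bis(methoxymethoxy)benzaldehyde
Conditions: MnO2, CH2Cl2, rt
Reagents that add atoms: none
Why: heterogeneous oxidation of a benzylic alcohol stops cleanly at the aldehyde.

Step 11
Reactants: 16 diethyl (4-hydroxybenzyl)phosphonate
Product: 17 diethyl [4-(methoxymethoxy)benzyl]phosphonate
Conditions: MOMCl, i-Pr2NEt, CH2Cl2, 0 °C to rt
Reagents that add atoms: chloromethyl methyl ether (MOMCl), COCCl
Why: phenol O-alkylation removes the acidic proton that would otherwise quench the phosphonate carbanion in step 12.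

Step 12
Reactants: 15 4-bromo-3,5-bis(methoxymethoxy)benzaldehyde; 17 diethyl [4-(methoxymethoxy)benzyl]phosphonate
Product: 18 (E)-2-bromo-1,3-bis(methoxymethoxy)-5-{2-[4-(methoxymethoxy)phenyl]ethenyl}benzene
Conditions: KOtBu, THF, 0 °C to rt
Reagents that add atoms: none
Why: Horner–Wadsworth–Emmons olefination of an aryl aldehyde with a benzylic phosphonate carbanion, whose reversible addition and syn-elimination of phosphate give the (E)-stilbene.

Step 13
Reactants: 11 rac-2-[3,5-bis(methoxymethoxy)phenyl]-2-{2,6-bis(methoxymethoxy)-4-[2-(4-(methoxymethoxy)phenyl)-2-oxoethyl]phenyl}-1-[4-(methoxymethoxy)phenyl]ethan-1-one; 18 (E)-2-bromo-1,3-bis(methoxymethoxy)-5-{2-[4-(methoxymethoxy)phenyl]ethenyl}benzene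
Product: 19 nona-MOM bis(1,2,2-triarylethanone), that is 11 in which one hydrogen of the CH2 group is replaced by the aryl group of 18 (C3 and C3' as an equilibrating mixture of stereoisomers)
Conditions: Pd2(dba)3 (cat.), P(t-Bu)3·HBF4, NaOtBu (3.5 equiv), toluene, 90 °C
Reagents that add atoms: none
Why: α-arylation of the benzylic CH2 enolate of 11 with the di-ortho-alkoxy aryl bromide under a bulky electron-rich monophosphine, the internal stilbene being a far poorer partner for the arylpalladium species than the enolate; C3 arises unselectively and remains enolisable.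

Step 14
Reactants: 19 nona-MOM bis(1,2,2-triarylethanone)
Product: 20 nona-MOM bis(carbinol), both ketones reduced, C3 and C3' (S), carbinol carbons C2 and C2' expected (S)
Conditions: RuCl[(S,S)-TsDPEN](p-cymene) (cat.), HCO2H/Et3N (1:1), DMF, 40 °C
Reagents that add atoms: none
Why: Proposed new method: Noyori–Ikariya transfer hydrogenation with dynamic kinetic resolution is established for aryl ketones with an enolisable α-stereocentre (cyclic α-aryl ketones, benzoin-type ketones) but not for acyclic α,α-diaryl ketones in which two aryl groups must be told apart; here the doubly benzylic C3–H and C3'–H should racemise through the enol in the amine-rich formate medium, the catalyst should set each carbinol as (S) through the CH/π contact of its arene with the 4-(methoxymethoxy)phenyl ketone, and Felkin–Anh matching (the 2,6-dioxygenated aryl group anti to the incoming hydride) should let only the (S)-configured C3 and C3' epimers react fast, so that both centres are fixed as (S) in one operation.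

Step 15
Reactants: 20 nona-MOM bis(carbinol)
Product: 23 (2S,3S)-3-[(2S,3S)-3-(3,5-dihydroxyphenyl)-4-hydroxy-2-(4-hydroxyphenyl)-2,3-dihydro-1-benzofuran-6-yl]-2-(4-hydroxyphenyl)-6-[(E)-2-(4-hydroxyphenyl)ethenyl]-2,3-dihydro-1-benzofuran-4-ol (CNP0248228.2), via MOM-free bis(carbinol) 21 (not isolated), via bis(p-quinone methide) 22 (not isolated)
Conditions: HCl (1 M in MeOH), degassed, 0.005 M, 40 °C, dark
Reagents that add atoms: none
Why: Acidic methanol transfers all nine methoxymethyl groups to the solvent, and each 4-hydroxybenzylic alcohol then loses water to a p-quinone methide (its O-protonated form is the 4-hydroxybenzyl cation), which the phenol oxygen ortho to C3a (C3a') captures at C2 (C2'). The closest known reaction type is the acid-mediated closure and cis-to-trans equilibration of 2-(4-oxyphenyl)-2,3-dihydrobenzofurans through 4-oxybenzylic cations. Both rings close in the 5-exo-trig mode, ring 1 by forming O1–C2 and ring 2 by forming O1'–C2'. The new stereocentres C2 and C2' are controlled by the fixed neighbours C3 and C3': capture is reversible under the acid, so each ring settles in the trans form in which the C2 aryl group avoids the C3 aryl group, and every carbinol epimer of 20 converges on one product. The step needs trans selectivity, which this thermodynamic control supplies, and needs no regiochemical choice, because the two ortho oxygens of ring A (and of ring B) are equivalent by rotation about C3–C3a (C3'–C3a') and no carbon nucleophile, the stilbene included, can reach either cation through a ring of feasible size.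

**Compound list**

1 | 4'-hydroxyacetophenone | CC(=O)c1ccc(O)cc1 | starting material
2 | 1-[4-(methoxymethoxy)phenyl]ethan-1-one | CC(=O)c1ccc(OCOC)cc1 | intermediate
3 | 5-bromoresorcinol | Oc1cc(O)cc(Br)c1 | starting material
4 | 1-bromo-3,5-bis(methoxymethoxy)benzene | COCOc1cc(Br)cc(OCOC)c1 | intermediate
5 | 2-[3,5-bis(methoxymethoxy)phenyl]-1-[4-(methoxymethoxy)phenyl]ethan-1-one | COCOc1ccc(cc1)C(=O)Cc1cc(OCOC)cc(OCOC)c1 | intermediate
6 | 5-chlororesorcinol | Oc1cc(O)cc(Cl)c1 | starting material
7 | 1-chloro-3,5-bis(methoxymethoxy)benzene | COCOc1cc(Cl)cc(OCOC)c1 | intermediate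
8 | [4-chloro-2,6-bis(methoxymethoxy)phenyl]lithium | [Li]c1c(OCOC)cc(Cl)cc1OCOC | intermediate (not isolated)
9 | 5-chloro-2-iodo-1,3-bis(methoxymethoxy)benzene | COCOc1cc(Cl)cc(OCOC)c1I | intermediate
10 | rac-2-[4-chloro-2,6-bis(methoxymethoxy)phenyl]-2-[3,5-bis(methoxymethoxy)phenyl]-1-[4-(methoxymethoxy)phenyl]ethan-1-one | COCOc1ccc(cc1)C(=O)C(c1cc(OCOC)cc(OCOC)c1)c1c(OCOC)cc(Cl)cc1OCOC | intermediate
11 | rac-2-[3,5-bis(methoxymethoxy)phenyl]-2-{2,6-bis(methoxymethoxy)-4-[2-(4-(methoxymethoxy)phenyl)-2-oxoethyl]phenyl}-1-[4-(methoxymethoxy)phenyl]ethan-1-one | COCOc1ccc(cc1)C(=O)Cc1cc(OCOC)c(c(OCOC)c1)C(C(=O)c1ccc(OCOC)cc1)c1cc(OCOC)cc(OCOC)c1 | intermediate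
12 | methyl 4-bromo-3,5-dihydroxybenzoate | COC(=O)c1cc(O)c(Br)c(O)c1 | starting material
13 | methyl 4-bromo-3,5-bis(methoxymethoxy)benzoate | COC(=O)c1cc(OCOC)c(Br)c(OCOC)c1 | intermediate
14 | [4-bromo-3,5-bis(methoxymethoxy)phenyl]methanol | OCc1cc(OCOC)c(Br)c(OCOC)c1 | intermediate
15 | 4-bromo-3,5-bis(methoxymethoxy)benzaldehyde | O=Cc1cc(OCOC)c(Br)c(OCOC)c1 | intermediate
16 | diethyl (4-hydroxybenzyl)phosphonate | CCOP(=O)(Cc1ccc(O)cc1)OCC | starting material
17 | diethyl [4-(methoxymethoxy)benzyl]phosphonate | CCOP(=O)(Cc1ccc(OCOC)cc1)OCC | intermediate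
18 | (E)-2-bromo-1,3-bis(methoxymethoxy)-5-{2-[4-(methoxymethoxy)phenyl]ethenyl}benzene | COCOc1ccc(/C=C/c2cc(OCOC)c(Br)c(OCOC)c2)cc1 | intermediate
19 | nona-MOM bis(1,2,2-triarylethanone): ring A (with the (E)-styryl group) and ring B on C3, ring B and the resorcinyl ring on C3', each of C3 and C3' bearing a 4-(methoxymethoxy)benzoyl group; stereoisomer mixture at C3 and C3' | COCOc1ccc(/C=C/c2cc(OCOC)c(c(OCOC)c2)C(C(=O)c2ccc(OCOC)cc2)c2cc(OCOC)c(c(OCOC)c2)C(C(=O)c2ccc(OCOC)cc2)c2cc(OCOC)cc(OCOC)c2)cc1 | intermediate
20 | nona-MOM bis(carbinol): 19 with both ketones reduced; C3 and C3' (S), carbinol carbons C2 and C2' expected (S) | COCOc1ccc(/C=C/c2cc(OCOC)c(c(OCOC)c2)[C@@H]([C@H](O)c2ccc(OCOC)cc2)c2cc(OCOC)c(c(OCOC)c2)[C@@H]([C@H](O)c2ccc(OCOC)cc2)c2cc(OCOC)cc(OCOC)c2)cc1 | intermediate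
21 | MOM-free bis(carbinol): 20 without its nine MOM groups | Oc1ccc(/C=C/c2cc(O)c(c(O)c2)[C@@H]([C@H](O)c2ccc(O)cc2)c2cc(O)c(c(O)c2)[C@@H]([C@H](O)c2ccc(O)cc2)c2cc(O)cc(O)c2)cc1 | intermediate (not isolated)
22 | bis(p-quinone methide): 21 after loss of two molecules of water, each 4-hydroxyphenyl carbinol now a 4-methylidenecyclohexa-2,5-dien-1-one; C3 and C3' as in 20 | Oc1ccc(/C=C/c2cc(O)c(c(O)c2)[C@@H](C=C2C=CC(=O)C=C2)c2cc(O)c(c(O)c2)[C@@H](C=C2C=CC(=O)C=C2)c2cc(O)cc(O)c2)cc1 | intermediate (not isolated)
23 | (2S,3S)-3-[(2S,3S)-3-(3,5-dihydroxyphenyl)-4-hydroxy-2-(4-hydroxyphenyl)-2,3-dihydro-1-benzofuran-6-yl]-2-(4-hydroxyphenyl)-6-[(E)-2-(4-hydroxyphenyl)ethenyl]-2,3-dihydro-1-benzofuran-4-ol | Oc1ccc(/C=C/c2cc(O)c3c(c2)O[C@H](c2ccc(O)cc2)[C@H]3c2cc(O)c3c(c2)O[C@H](c2ccc(O)cc2)[C@H]3c2cc(O)cc(O)c2)cc1 | target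

**Step count and risks**

Total step count: 15. Longest linear sequence: 7 steps (steps 4, 5, 6, 7, 13, 14, 15).

Steps most likely to fail:

1. Step 14 (proposed new method). Enolisation at the congested C3 and C3' may lag behind hydride transfer, turning the dynamic resolution into a plain kinetic one. The transition state may also fail to discriminate the two α-aryl groups, so that both C3 epimers are reduced, or the hindered electron-rich ketones may react too slowly. Fallback by known chemistry (resolution instead of asymmetric catalysis), setting out from 19 and returning at 23: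
   - 19 is reduced without stereocontrol by NaBH4 in THF/MeOH at 0 °C to the stereorandom nona-MOM bis(carbinol) F1.
   - F1 is treated with HCl in methanol as in step 15, which still closes both rings trans and gives the trans,trans trimer as a mixture of four stereoisomers F2 (two racemic diastereomers that differ in the relation between ring 1 and ring 2).
   - The diastereomers are separated by reverse-phase HPLC, and the racemate containing the target is resolved by preparative HPLC on an amylose tris(3,5-dimethylphenylcarbamate) stationary phase to give 23.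

2. Step 15 (key step). Removal of nine MOM groups is slow, so the benzylic cations coexist for a long time with free resorcinol rings and the stilbene in protic acid. Loss of the C3 or C3' proton from a cation followed by reprotonation would erode the configuration set in step 14, and intermolecular Friedel–Crafts capture would give oligomers. Fallback, setting out from 20 and returning at 23, in which ring closure is separated from deprotection and the nucleophile is changed:
   - 20 is treated with Sc(OTf)3 (cat.) and methanol (5 equiv) in CH2Cl2 at −20 °C. The ortho MOM-ether oxygen itself captures each benzylic cation, and the resulting oxonium ion expels the methoxymethyl cation to methanol, so both rings close on the fully protected substrate to give the hepta-MOM ether of the target F3.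
   - The remaining MOM groups are then removed with dilute HCl in methanol at rt, where the rings are already in their trans resting state, to give 23.

3. Step 13. Transmetalation of the di-ortho-substituted arylpalladium bromide with the secondary, doubly deprotonated enolate may be slow, which would lead to protodebromination of 18 or to carbopalladation of its stilbene. Fallback, setting out from 2, 18 and 10 and returning at 19 (it replaces steps 7 and 13 by reversing the order of bond formation):
   - The hindered bromide 18 is coupled first with the primary enolate of 2 (Pd(OAc)2, XPhos, NaOtBu, toluene, 80 °C) to give the deoxybenzoin 2-{2,6-bis(methoxymethoxy)-4-[(E)-2-(4-(methoxymethoxy)phenyl)ethenyl]phenyl}-1-[4-(methoxymethoxy)phenyl]ethan-1-one F4.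
   - The enolate of F4 is then arylated with the unhindered aryl chloride 10 (Pd(OAc)2, XPhos, NaOtBu, toluene, 100 °C) to give 19.

**Further compounds**

F1 | step 14 | stereorandom nona-MOM bis(carbinol), all stereoisomers at C2, C3, C2' and C3' | COCOc1ccc(/C=C/c2cc(OCOC)c(c(OCOC)c2)C(C(O)c2ccc(OCOC)cc2)c2cc(OCOC)c(c(OCOC)c2)C(C(O)c2ccc(OCOC)cc2)c2cc(OCOC)cc(OCOC)c2)cc1
F2 | step 14 | trans,trans trimer as a mixture of four stereoisomers (each dihydrofuran ring trans; racemate of 23 plus the racemic diastereomer) | Oc1ccc(/C=C/c2cc(O)c3c(c2)OC(c2ccc(O)cc2)C3c2cc(O)c3c(c2)OC(c2ccc(O)cc2)C3c2cc(O)cc(O)c2)cc1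
F3 | step 15 | hepta-MOM ether of 23, (2S,3S,2'S,3'S) | COCOc1ccc(/C=C/c2cc(OCOC)c3c(c2)O[C@H](c2ccc(OCOC)cc2)[C@H]3c2cc(OCOC)c3c(c2)O[C@H](c2ccc(OCOC)cc2)[C@H]3c2cc(OCOC)cc(OCOC)c2)cc1
F4 | step 13 | 2-{2,6-bis(methoxymethoxy)-4-[(E)-2-(4-(methoxymethoxy)phenyl)ethenyl]phenyl}-1-[4-(methoxymethoxy)phenyl]ethan-1-one | COCOc1ccc(/C=C/c2cc(OCOC)c(CC(=O)c3ccc(OCOC)cc3)c(OCOC)c2)cc1
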